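## Structural features

The target is a monocyclic 3,4-dihydro-2H-pyran (O1, C2–C6). C5=C6–O1 together with the C5 methoxycarbonyl group forms a vinylogous carbonate. C2 carries a methyl group, C3 a hydroxymethyl group, and C4 a two-carbon arm (C8, C9) whose carboxyl carbon C9 is esterified with the primary hydroxyl of hydroxytyrosol; the catechol is free.

The three stereocentres C2, C3 and C4 are contiguous, (2R,3R,4S). Their substituents alternate between the ring faces: 2,3-trans and 3,4-trans, hence 2,4-cis.

Fragile points are:
- the catechol (air and base);
- the C3 hydroxymethyl group, which can reach the C9 ester through a six-membered transition state and expel the arylethanol;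
- the enol ether carbon C6 (acid hydration, conjugate addition);
- two different esters (C5 methyl, C9 arylethyl) that must be kept apart.

The real difficulty is not the ring. It is the control of three adjacent stereocentres, in the absolute sense, on a ring with no strong conformational anchor, while C9 is brought to the acid level next to an existing ester at C5.

The key step exploits the fact that O1=C6–C5(CO2Me)=C4 is a 1-oxadiene of the alkylidene formylacetate type and C2–C3 is a two-carbon dienophile. An aldehyde (C4, C8, C9), a formylacetate (C5, C6, O1, ester) and an enol ether (C2, C3, CH2O) therefore supply every ring atom. A methyl-bearing C2 cannot be the donor terminus of an electron-rich dienophile, so C2 enters as an acetal carbon and receives the methyl group afterwards.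

## Logic of the disconnections

19 is taken back to 18 by restoring three O–Si bonds. The catechol and the C3 hydroxyl stay masked to the very end, and one fluoride operation frees all three. The forward step must be non-basic and near neutral so that the freed C3 hydroxyl does not attack C9.

18 is cut at the C9(=O)–O bond into 14 and 17. This separates the aromatic part from the chiral part and makes the route convergent. The forward step needs a carboxyl activation that spares the enol ether, and 17 must offer only its primary hydroxyl. 17 goes back through 16 to 15 by O–Si cuts: exhaustive silylation followed by selective release of the alkyl silyl ether.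

14 is related to 12 (through 13) by an oxidation-level change at C9, with no skeletal bond cut. C9 travels as an ether because a C9 carbonyl would turn the aldehyde component of the key step into a second 1,3-dicarbonyl compound. The forward oxidation must leave the enol ether and the silyl ether alone. 12 goes back to 11 by the O–CH2Ar bond of the benzyl-type ether.

11 is cut at the C2–CH3 bond to 10. An alkoxy group at C2 is what makes C2–C3 an electron-rich dienophile, and it leaves an acetal that can ionise. The forward step must ionise the exocyclic C–O bond and deliver methyl to the face opposite the C3 substituent.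

10 is cut at C4=C5 (condensation) and at O1–C2 and C3–C4 (cycloaddition) into 3, 5 and 8, with 9 as the oxadiene. This removes the ring and all three stereocentres at once and leaves three small achiral pieces. The forward step must be endo-selective, must keep the enol ether geometry, and must distinguish the two faces of C4.

3 goes back through 2 to 1 (oxidation level, then one O–C bond). 5 goes back to 4 (acetal). 8 goes back through 7 to 6 (O–Si bond, then ester reduction). Each needs only standard functional-group chemistry.

## Other disconnections considered

Alternative 1: The cut is C3–C4, made by a sigmatropic shift. The precursor is the cis dioxanone A1, (2R,6R)-2-[(1Z)-4-(4-methoxybenzyloxy)but-1-enyl]-6-methyl-1,3-dioxan-4-one, built from a chiral-pool β-hydroxy acid and a (Z)-enal. In the forward step the silyl ketene acetal of A1 undergoes an Ireland–Claisen [3,3] shift through a boat transition state held by the dioxanone. This forms C3–C4, moves the alkene to C5=C6 and contracts the ring to the dihydropyran acid A2.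
- In its favour: the C2 methyl stereocentre is present from the start, and C3 and C4 are set by intramolecular chirality transfer with no external chiral catalyst. On the security of absolute and relative configuration, and on C2 in particular, this is better than the chosen plan, which needs a catalyst-controlled intermolecular cycloaddition and a separate methylation.
- Against it here: A2 lacks the C5 ester and has C3 at the acid level. The C3 acid must be reduced and protected, and C5 of an unactivated enol ether must be acylated and converted to the methyl ester, before the same arm oxidation and esterification as in the chosen route. The (Z)-enal and the cis acetalisation are further demands, and the enolisable dioxanone can open by β-elimination.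
- Comparison: the mechanism is more predictable than the chosen one. Structurally, the chosen cycloaddition delivers the complete vinylogous carbonate in one step. In step economy the chosen plan is clearly shorter after the key step.

Alternative 2: The cut removes the ring oxygen (O1–C2 and O1–C6) to reveal the all-trans cyclopentanone A3. In the forward step a peracid inserts oxygen between the carbonyl carbon and the methyl-bearing carbon (Baeyer–Villiger), with migration of the more substituted carbon and retention, to give lactone A4.
- In its favour: the relative configuration of a trisubstituted cyclopentanone is under thermodynamic control (C2 is epimerisable next to the ketone), and the migratory preference gives the right regiochemistry. The methyl group is present before ring formation. In robustness of the three stereocentres it is the equal of, or better than, the chosen plan, and it avoids ionisation at C2.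
- Against it here: A4 is a saturated lactone. Both the C5 methoxycarbonyl group and the C5=C6 enol ether still have to be made (acylation at C5, partial reduction of the lactone carbonyl, dehydration), in the presence of two other esters. The tert-butyl ester must later be exchanged for the arylethyl ester. The absolute configuration of A3 needs its own asymmetric step.
- Comparison: mechanistically the oxygen insertion is at least as reliable as any step of the chosen route. Structurally it stops one oxidation pattern short of the target ring. In step economy it is markedly worse.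

Alternative 3: The cut is O1–C6 and C4–C5. The precursors are the hydroxy enoate A5 and methyl propiolate A6. In the forward step the C2 alkoxide of A5 adds to A6, and the resulting vinyl anion (allenolate) closes 6-exo onto the (E)-enoate. This gives A7, the tris-silyl ether of the target, which is identical with 18.
- In its favour: it is the most convergent. The arylethyl ester, the C5 ester and the enol ether are all in place after the key step, and A7 is one deprotection from 19. After the key step this is better than the chosen plan (one step against five). C2 and C3 come from reliable acyclic anti-selective chemistry, which is equal to or better than the chosen plan for C2.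
- Against it here: only C4 is formed in the key step, and its configuration rests on 1,2-induction from C3 in an anionic closure. The vinyl anion is likely to be protonated before it reaches the unactivated enoate, which would leave an acyclic β-alkoxyacrylate that cannot be closed without losing C5=C6. The anti stereodiad of A5 costs several steps, and a basic alkoxide is generated next to a labile ester.
- Comparison: the chosen plan forms two bonds in one concerted event that ties C3 to C4; this route needs two consecutive anionic additions to outrun proton transfer. Overall step economy is comparable: better after the key step, worse before it.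

Key step: step 6

Remarks on the chemistry, made before the steps:
- Pyran locants (O1, C2–C6, arm carbons C8 and C9) are used for all intermediates.
- The isomer of 9 that can act as the oxadiene has the arm anti to the formyl group. Because the ester outranks the formyl group in the sequence rules, this isomer is Z.
- A two-point chelate between the formyl and ester oxygens would hold both carbonyl groups s-trans to C4=C5, which is a Michael-acceptor geometry and not an s-cis oxadiene. A Lewis acid that binds the formyl oxygen alone is therefore used. The amine salt finishes the condensation first, because free amine would bind the Lewis acid.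
- The two mirror-image complexes made from cis-1-aminoindan-2-ol are equally accessible. The complex that leaves the Re face of C4 open is the one used.

## Steps

Step 1
Reactants: 1 propane-1,3-diol
Product: 2 3-(4-methoxybenzyloxy)propan-1-ol
Conditions: NaH (1.0 equiv), 1 (3 equiv), THF, 0 °C; PMBCl (1.0 equiv), Bu4NI (cat.), 0 → 20 °C
Reagents that add atoms: 4-methoxybenzyl chloride, COc1ccc(CCl)cc1
Why: Williamson etherification of the mono-alkoxide; the excess of diol keeps dialkylation low and is washed out with water.

Step 2
Reactants: 2 3-(4-methoxybenzyloxy)propan-1-ol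
Product: 3 3-(4-methoxybenzyloxy)propanal
Conditions: (COCl)2, DMSO, CH2Cl2, −78 °C; Et3N, −78 → 0 °C
Reagents that add atoms: none
Why: Swern oxidation stops at the aldehyde and runs cold, so the β-alkoxy aldehyde should not lose its alkoxy group; 3 is used without storage.

Step 3
Reactants: 4 methyl 3,3-dimethoxypropanoate
Product: 5 methyl 3-oxopropanoate (methyl formylacetate)
Conditions: 2 M aq. HCl, THF, 0 → 20 °C; extraction into CH2Cl2, dried, used at once
Reagents that add atoms: water, O
Why: Acid-catalysed acetal hydrolysis leaves the methyl ester intact; 5 self-condenses on standing, so it is kept as a cold, dry solution for step 6.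

Step 4
Reactants: 6 ethyl (E)-3-ethoxyprop-2-enoate
Product: 7 (E)-3-ethoxyprop-2-en-1-ol
Conditions: DIBAL-H (2.2 equiv), CH2Cl2, −78 → 0 °C; aq. potassium sodium tartrate
Reagents that add atoms: none
Why: DIBAL-H reduction of the conjugated ester goes 1,2 to the allylic alcohol and leaves the enol ether and its E geometry untouched; the tartrate work-up avoids the acid that would hydrolyse the enol ether.

Step 5
Reactants: 7 (E)-3-ethoxyprop-2-en-1-ol
Product: 8 (E)-tert-butyl(3-ethoxyprop-2-enyloxy)dimethylsilane
Conditions: TBSCl, imidazole, CH2Cl2, 0 → 20 °C
Reagents that add atoms: tert-butyldimethylsilyl chloride, CC(C)(C)[Si](C)(C)Cl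
Why: Imidazole-promoted silylation of the primary allylic alcohol; the hindered silyl ether is stable to the amine salt and the Lewis acids that follow and is a poor neighbouring group.

Step 6
Reactants: 3 3-(4-methoxybenzyloxy)propanal, 5 methyl 3-oxopropanoate, 8 (E)-tert-butyl(3-ethoxyprop-2-enyloxy)dimethylsilane
Product: 10 methyl (2S,3R,4S)-3-(tert-butyldimethylsilyloxymethyl)-2-ethoxy-4-[2-(4-methoxybenzyloxy)ethyl]-3,4-dihydro-2H-pyran-5-carboxylate, via alkylidene formylacetate 9 (not isolated)
Conditions: 3, 5 (1.2 equiv), piperidinium acetate (5 mol%), 4 Å MS, CH2Cl2, 0 °C; then 8 (1.5 equiv), [CrCl(L)] (7.5 mol%; L = dianion of the salicylaldimine from 3-(1-adamantyl)-2-hydroxy-5-methylbenzaldehyde and cis-1-aminoindan-2-ol, in the enantiomer that leads to the 4S series), −30 → 0 °C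
Reagents that add atoms: none
Why: The amine salt condenses 3 with 5 (Knoevenagel) to 9, whose double-bond isomers interconvert under the same catalyst, and only the Z isomer can reach the s-cis O1=C6–C5=C4 array with the arm on the outside. The trivalent chromium complex binds the formyl oxygen at one point, which lowers the LUMO and leaves the s-cis oxadiene intact, and 8 then adds in a concerted but asynchronous inverse-electron-demand oxa-Diels–Alder reaction in which C3–C4 runs ahead of O1–C2. The closest known reaction types are the thermal domino Knoevenagel/oxa-Diels–Alder reaction of 1,3-dicarbonyl compounds with aldehydes and enol ethers and the endo-selective cycloaddition of α,β-unsaturated aldehydes with enol ethers under chromium salicylaldimine catalysis. The dihydropyran ring is closed by the intermolecular [4+2] cycloaddition itself, two σ bonds being made in one step. C4 is set by the catalyst, which must leave the Re face of C4 open; C3 is set relative to C4 because the addition is suprafacial on the E enol ether with the ethoxy group endo, so the silyloxymethyl group is exo and ends trans to the C4 arm; C2 follows from the same endo approach (ethoxy cis to the arm) and is of no later consequence. Regiochemistry is secured by polarity: the nucleophilic β-carbon of 8 meets the electrophilic C4 and the oxygen meets the acetal carbon. The step needs endo over exo selectivity, supplied by the Lewis acid and the donor oxygen, and dominance of the catalysed over the thermal pathway, for which the low temperature and the late addition of 8 are chosen.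

Step 7
Reactants: 10 methyl (2S,3R,4S)-3-(tert-butyldimethylsilyloxymethyl)-2-ethoxy-4-[2-(4-methoxybenzyloxy)ethyl]-3,4-dihydro-2H-pyran-5-carboxylate
Product: 11 methyl (2R,3R,4S)-3-(tert-butyldimethylsilyloxymethyl)-4-[2-(4-methoxybenzyloxy)ethyl]-2-methyl-3,4-dihydro-2H-pyran-5-carboxylate
Conditions: AlMe3 (4 equiv), CH2Cl2, −78 °C, 15 min; TMSOTf (1.2 equiv), −78 → −40 °C; aq. potassium sodium tartrate
Reagents that add atoms: trimethylaluminium, C[Al](C)C
Why: Lewis acid-mediated substitution of a cyclic acetal by an organoaluminium reagent (oxocarbenium alkylation): pre-complexed AlMe3 ties up the ether and ester oxygens, TMSOTf ionises the exocyclic C2–OEt bond, and methyl is transferred to C2. The cation is a flattened half-chair in which the C4 arm sits pseudo-axial to avoid the C5 ester, so the trans C3 substituent is pseudo-axial too, and attack anti to it should give the 2,3-trans (2R) product.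

Step 8
Reactants: 11 methyl (2R,3R,4S)-3-(tert-butyldimethylsilyloxymethyl)-4-[2-(4-methoxybenzyloxy)ethyl]-2-methyl-3,4-dihydro-2H-pyran-5-carboxylate
Product: 12 methyl (2R,3R,4S)-3-(tert-butyldimethylsilyloxymethyl)-4-(2-hydroxyethyl)-2-methyl-3,4-dihydro-2H-pyran-5-carboxylate
Conditions: DDQ (1.3 equiv), CH2Cl2/pH 7 phosphate buffer (10:1), 0 °C
Reagents that add atoms: none
Why: Oxidative cleavage of the 4-methoxybenzyl ether by DDQ (benzylic oxidation, then hydrolysis of the oxocarbenium ion); the acceptor-substituted enol ether and the silyl ether are much harder to oxidise, and the buffer keeps the medium from turning acidic. 12 is taken on directly.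

Step 9
Reactants: 12 methyl (2R,3R,4S)-3-(tert-butyldimethylsilyloxymethyl)-4-(2-hydroxyethyl)-2-methyl-3,4-dihydro-2H-pyran-5-carboxylate
Product: 14 2-[(2R,3R,4S)-3-(tert-butyldimethylsilyloxymethyl)-5-(methoxycarbonyl)-2-methyl-3,4-dihydro-2H-pyran-4-yl]acetic acid, via aldehyde 13 (not isolated)
Conditions: TEMPO (0.2 equiv), PhI(OAc)2 (2.5 equiv), MeCN/H2O (1:1), 20 °C
Reagents that add atoms: water, O
Why: Nitroxyl-catalysed oxidation takes the primary alcohol to the aldehyde, whose hydrate is oxidised on to the acid in the same pot; the medium is metal-free and near neutral, and C4 is not α to the new carbonyl, so no stereocentre is at risk.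

Step 10
Reactants: 15 hydroxytyrosol, 2-(3,4-dihydroxyphenyl)ethanol
Product: 16 tert-butyl{2-[3,4-bis(tert-butyldimethylsilyloxy)phenyl]ethoxy}dimethylsilane
Conditions: TBSCl (3.6 equiv), imidazole (7 equiv), DMF, 20 °C
Reagents that add atoms: tert-butyldimethylsilyl chloride, CC(C)(C)[Si](C)(C)Cl
Why: Exhaustive imidazole-mediated silylation of all three hydroxyls, so no discrimination between them is needed at this stage.

Step 11
Reactants: 16 tert-butyl{2-[3,4-bis(tert-butyldimethylsilyloxy)phenyl]ethoxy}dimethylsilane
Product: 17 2-[3,4-bis(tert-butyldimethylsilyloxy)phenyl]ethanol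
Conditions: camphorsulfonic acid (0.1 equiv), MeOH/CH2Cl2 (1:1), 0 °C
Reagents that add atoms: none
Why: Selective acid-catalysed methanolysis: the primary alkyl silyl ether is cleaved, while the aryl silyl ethers, whose oxygen is poorly basic, resist acid.

Step 12
Reactants: 14 2-[(2R,3R,4S)-3-(tert-butyldimethylsilyloxymethyl)-5-(methoxycarbonyl)-2-methyl-3,4-dihydro-2H-pyran-4-yl]acetic acid, 17 2-[3,4-bis(tert-butyldimethylsilyloxy)phenyl]ethanol
Product: 18 methyl (2R,3R,4S)-4-(2-{2-[3,4-bis(tert-butyldimethylsilyloxy)phenyl]ethoxy}-2-oxoethyl)-3-(tert-butyldimethylsilyloxymethyl)-2-methyl-3,4-dihydro-2H-pyran-5-carboxylate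
Conditions: EDC·HCl (1.5 equiv), DMAP (0.2 equiv), CH2Cl2, 0 → 20 °C
Reagents that add atoms: none
Why: Steglich esterification (carbodiimide activation, acyl transfer by DMAP) of a primary alcohol; the acid has no α-stereocentre, so nothing can epimerise.

Step 13
Reactants: 18 methyl (2R,3R,4S)-4-(2-{2-[3,4-bis(tert-butyldimethylsilyloxy)phenyl]ethoxy}-2-oxoethyl)-3-(tert-butyldimethylsilyloxymethyl)-2-methyl-3,4-dihydro-2H-pyran-5-carboxylate
Product: 19 methyl (2R,3R,4S)-4-{2-[2-(3,4-dihydroxyphenyl)ethoxy]-2-oxoethyl}-3-(hydroxymethyl)-2-methyl-3,4-dihydro-2H-pyran-5-carboxylate (CNP0204147.1)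
Conditions: HF·pyridine, pyridine, THF, 0 → 20 °C, argon
Reagents that add atoms: none
Why: Fluoride-mediated cleavage of one alkyl and two aryl silyl ethers in a single operation; the buffered, slightly acidic medium keeps the catechol protonated and avoids the alkoxide that would drive lactonisation of the C3 hydroxymethyl group onto the C9 ester.

## Compound list

1 | propane-1,3-diol | OCCCO | starting material
2 | 3-(4-methoxybenzyloxy)propan-1-ol | OCCCOCc1ccc(OC)cc1 | intermediate
3 | 3-(4-methoxybenzyloxy)propanal | O=CCCOCc1ccc(OC)cc1 | intermediate
4 | methyl 3,3-dimethoxypropanoate | COC(OC)CC(=O)OC | starting material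
5 | methyl 3-oxopropanoate | COC(=O)CC=O | intermediate
6 | ethyl (E)-3-ethoxyprop-2-enoate | CCO/C=C/C(=O)OCC | starting material
7 | (E)-3-ethoxyprop-2-en-1-ol | CCO/C=C/CO | intermediate
8 | (E)-tert-butyl(3-ethoxyprop-2-enyloxy)dimethylsilane | CCO/C=C/CO[Si](C)(C)C(C)(C)C | intermediate
9 | methyl (2Z)-2-formyl-5-(4-methoxybenzyloxy)pent-2-enoate | COC(=O)/C(C=O)=C\CCOCc1ccc(OC)cc1 | intermediate (not isolated)
10 | methyl (2S,3R,4S)-3-(tert-butyldimethylsilyloxymethyl)-2-ethoxy-4-[2-(4-methoxybenzyloxy)ethyl]-3,4-dihydro-2H-pyran-5-carboxylate | COC(=O)C1=CO[C@H](OCC)[C@@H](CO[Si](C)(C)C(C)(C)C)[C@@H]1CCOCc1ccc(OC)cc1 | intermediate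
11 | methyl (2R,3R,4S)-3-(tert-butyldimethylsilyloxymethyl)-4-[2-(4-methoxybenzyloxy)ethyl]-2-methyl-3,4-dihydro-2H-pyran-5-carboxylate | COC(=O)C1=CO[C@H](C)[C@@H](CO[Si](C)(C)C(C)(C)C)[C@@H]1CCOCc1ccc(OC)cc1 | intermediate
12 | methyl (2R,3R,4S)-3-(tert-butyldimethylsilyloxymethyl)-4-(2-hydroxyethyl)-2-methyl-3,4-dihydro-2H-pyran-5-carboxylate | COC(=O)C1=CO[C@H](C)[C@@H](CO[Si](C)(C)C(C)(C)C)[C@@H]1CCO | intermediate
13 | methyl (2R,3R,4S)-3-(tert-butyldimethylsilyloxymethyl)-2-methyl-4-(2-oxoethyl)-3,4-dihydro-2H-pyran-5-carboxylate | COC(=O)C1=CO[C@H](C)[C@@H](CO[Si](C)(C)C(C)(C)C)[C@@H]1CC=O | intermediate (not isolated)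
14 | 2-[(2R,3R,4S)-3-(tert-butyldimethylsilyloxymethyl)-5-(methoxycarbonyl)-2-methyl-3,4-dihydro-2H-pyran-4-yl]acetic acid | COC(=O)C1=CO[C@H](C)[C@@H](CO[Si](C)(C)C(C)(C)C)[C@@H]1CC(=O)O | intermediate
15 | hydroxytyrosol, 2-(3,4-dihydroxyphenyl)ethanol | OCCc1ccc(O)c(O)c1 | starting material
16 | tert-butyl{2-[3,4-bis(tert-butyldimethylsilyloxy)phenyl]ethoxy}dimethylsilane | CC(C)(C)[Si](C)(C)OCCc1ccc(O[Si](C)(C)C(C)(C)C)c(O[Si](C)(C)C(C)(C)C)c1 | intermediate
17 | 2-[3,4-bis(tert-butyldimethylsilyloxy)phenyl]ethanol | OCCc1ccc(O[Si](C)(C)C(C)(C)C)c(O[Si](C)(C)C(C)(C)C)c1 | intermediate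
18 | methyl (2R,3R,4S)-4-(2-{2-[3,4-bis(tert-butyldimethylsilyloxy)phenyl]ethoxy}-2-oxoethyl)-3-(tert-butyldimethylsilyloxymethyl)-2-methyl-3,4-dihydro-2H-pyran-5-carboxylate | COC(=O)C1=CO[C@H](C)[C@@H](CO[Si](C)(C)C(C)(C)C)[C@@H]1CC(=O)OCCc1ccc(O[Si](C)(C)C(C)(C)C)c(O[Si](C)(C)C(C)(C)C)c1 | intermediate
19 | methyl (2R,3R,4S)-4-{2-[2-(3,4-dihydroxyphenyl)ethoxy]-2-oxoethyl}-3-(hydroxymethyl)-2-methyl-3,4-dihydro-2H-pyran-5-carboxylate | COC(=O)C1=CO[C@H](C)[C@@H](CO)[C@@H]1CC(=O)OCCc1ccc(O)c(O)c1 | target

## Step count and least certain steps

Total step count: 13. Longest linear sequence: 8 steps (1, 2, 6, 7, 8, 9, 12, 13, from propane-1,3-diol).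

**Step 6 (key step).** The most likely failure is poor facial selectivity. 9 is electrophilic enough to add 8 without the catalyst, and this racemic thermal pathway competes with the catalysed one. A second danger is loss of the C9 alkoxy group from 9 by vinylogous β-elimination under the amine salt, and a third is erosion of endo selectivity.

Fallback (auxiliary control in place of catalyst control; sets out from 3 and 5, returns at 11):
- (1R,2S)-2-Phenylcyclohexanol is added to ethyl propiolate (N-methylmorpholine, CH2Cl2) to give ethyl (E)-3-[(1R,2S)-2-phenylcyclohexyloxy]prop-2-enoate F1.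
- DIBAL-H reduction gives (E)-3-[(1R,2S)-2-phenylcyclohexyloxy]prop-2-en-1-ol F2.
- Silylation gives tert-butyldimethyl{(E)-3-[(1R,2S)-2-phenylcyclohexyloxy]prop-2-enyloxy}silane F3.
- F3 replaces 8 in the condensation and cycloaddition with 3 and 5 (CH2Cl2, 20 °C, or Yb(fod)3 as catalyst), where the auxiliary shields one face of the dienophile. The product is methyl 3-(tert-butyldimethylsilyloxymethyl)-4-[2-(4-methoxybenzyloxy)ethyl]-2-[(1R,2S)-2-phenylcyclohexyloxy]-3,4-dihydro-2H-pyran-5-carboxylate F4.
- The conditions of step 7 expel the auxiliary as the leaving group and give 11.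

The antipode of the auxiliary is used if the sense of induction requires it.

**Step 7.** The most likely failure is ionisation in the wrong sense. The vinylogous ester can assist cleavage of the ring C2–O1 bond instead of the exocyclic one. Alternatively, the ether oxygen of the cis C4 arm can capture the cation with loss of the benzyl group. If the diequatorial cation reacts, the facial bias is also weak.

Fallback (tethered delivery; sets out from 10, returns at 12):
- DDQ removes the benzyl-type ether of 10 to give methyl (2S,3R,4S)-3-(tert-butyldimethylsilyloxymethyl)-2-ethoxy-4-(2-hydroxyethyl)-3,4-dihydro-2H-pyran-5-carboxylate F5.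
- Pyridinium p-toluenesulfonate in CH2Cl2 exchanges the ethoxy group for the arm hydroxyl to give the bridged acetal methyl 9-(tert-butyldimethylsilyloxymethyl)-2,8-dioxabicyclo[3.3.1]non-3-ene-4-carboxylate F6. The bridge can only form on the face of the C4 arm.
- AlMe3 (CH2Cl2, 0 °C) coordinates the bridging oxygen, opens that C–O bond and hands methyl to the same face. This is the known retentive opening of bridged bicyclic acetals by organoaluminium reagents. It gives 12 directly, with C2 fixed cis to the arm and trans to C3.

**Step 9.** The most likely failure is attack of the oxoammonium oxidant on the electron-rich enol ether, or slow oxidation of the aldehyde hydrate during which 12 or 13 degrade (for example by lactonisation of 12 onto the C5 ester).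

Fallback (two separate oxidations with a chlorite in place of the oxoammonium species; sets out from 12, returns at 14; no new compound, F0): 12 is oxidised with DMP (the triacetoxy periodinane, NaHCO3, CH2Cl2) and 13 is isolated. 13 is then converted to 14 by Pinnick oxidation (NaClO2, NaH2PO4, 2-methylbut-2-ene, t-BuOH/H2O), in which the alkene scavenger protects the enol ether.

**Step 13.** The most likely failure is uneven cleavage of three silyl ethers. This would force long exposure, during which the freed C3 hydroxymethyl group can attack the C9 ester (six-membered lactone, loss of the arylethanol) and the catechol can oxidise on work-up.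

Fallback (no phenol protection; sets out from 14 and 15, returns at 19): Mitsunobu esterification (PPh3, DIAD, THF, 0 °C) couples 14 with the aliphatic hydroxyl of 15; the carboxylic acid is far more acidic than the phenols and is the only competent nucleophile. The product is methyl (2R,3R,4S)-3-(tert-butyldimethylsilyloxymethyl)-4-{2-[2-(3,4-dihydroxyphenyl)ethoxy]-2-oxoethyl}-2-methyl-3,4-dihydro-2H-pyran-5-carboxylate F7. Its single alkyl silyl ether is then removed briefly with HF·pyridine to give 19. Steps 10 to 12 are bypassed.

## Further compounds

F1 | step 6 | ethyl (E)-3-[(1R,2S)-2-phenylcyclohexyloxy]prop-2-enoate | CCOC(=O)/C=C/O[C@@H]1CCCC[C@H]1c1ccccc1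
F2 | step 6 | (E)-3-[(1R,2S)-2-phenylcyclohexyloxy]prop-2-en-1-ol | OC/C=C/O[C@@H]1CCCC[C@H]1c1ccccc1
F3 | step 6 | tert-butyldimethyl{(E)-3-[(1R,2S)-2-phenylcyclohexyloxy]prop-2-enyloxy}silane | CC(C)(C)[Si](C)(C)OC/C=C/O[C@@H]1CCCC[C@H]1c1ccccc1
F4 | step 6 | methyl 3-(tert-butyldimethylsilyloxymethyl)-4-[2-(4-methoxybenzyloxy)ethyl]-2-[(1R,2S)-2-phenylcyclohexyloxy]-3,4-dihydro-2H-pyran-5-carboxylate (ring configured as 10) | COC(=O)C1=CO[C@H](O[C@@H]2CCCC[C@H]2c2ccccc2)[C@@H](CO[Si](C)(C)C(C)(C)C)[C@@H]1CCOCc1ccc(OC)cc1
F5 | step 7 | methyl (2S,3R,4S)-3-(tert-butyldimethylsilyloxymethyl)-2-ethoxy-4-(2-hydroxyethyl)-3,4-dihydro-2H-pyran-5-carboxylate | COC(=O)C1=CO[C@H](OCC)[C@@H](CO[Si](C)(C)C(C)(C)C)[C@@H]1CCO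
F6 | step 7 | methyl 9-(tert-butyldimethylsilyloxymethyl)-2,8-dioxabicyclo[3.3.1]non-3-ene-4-carboxylate (bridged acetal, stereocentres as in 10) | COC(=O)C1=CO[C@@H]2OCC[C@H]1[C@@H]2CO[Si](C)(C)C(C)(C)C
F0 | step 9 | none | none
F7 | step 13 | methyl (2R,3R,4S)-3-(tert-butyldimethylsilyloxymethyl)-4-{2-[2-(3,4-dihydroxyphenyl)ethoxy]-2-oxoethyl}-2-methyl-3,4-dihydro-2H-pyran-5-carboxylate | COC(=O)C1=CO[C@H](C)[C@@H](CO[Si](C)(C)C(C)(C)C)[C@@H]1CC(=O)OCCc1ccc(O)c(O)c1
A1 | alternative 1 | (2R,6R)-2-[(1Z)-4-(4-methoxybenzyloxy)but-1-enyl]-6-methyl-1,3-dioxan-4-one (2,6-cis) | C[C@@H]1CC(=O)O[C@H](/C=C\CCOCc2ccc(OC)cc2)O1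
A2 | alternative 1 | 2,3-trans-3,4-trans-4-[2-(4-methoxybenzyloxy)ethyl]-2-methyl-3,4-dihydro-2H-pyran-3-carboxylic acid | C1=CO[C@H](C)[C@@H](C(=O)O)[C@@H]1CCOCc1ccc(OC)cc1
A3 | alternative 2 | tert-butyl 2-[all-trans-2-(tert-butyldimethylsilyloxymethyl)-3-methyl-4-oxocyclopentyl]acetate | C1C(=O)[C@H](C)[C@@H](CO[Si](C)(C)C(C)(C)C)[C@@H]1CC(=O)OC(C)(C)C
A4 | alternative 2 | tert-butyl 2-[2,3-trans-3,4-trans-3-(tert-butyldimethylsilyloxymethyl)-2-methyl-6-oxotetrahydropyran-4-yl]acetate | C1C(=O)O[C@H](C)[C@@H](CO[Si](C)(C)C(C)(C)C)[C@@H]1CC(=O)OC(C)(C)C
A5 | alternative 3 | 2-[3,4-bis(tert-butyldimethylsilyloxy)phenyl]ethyl (2E,4R,5R)-4-(tert-butyldimethylsilyloxymethyl)-5-hydroxyhex-2-enoate | C[C@@H](O)[C@@H](CO[Si](C)(C)C(C)(C)C)/C=C/C(=O)OCCc1ccc(O[Si](C)(C)C(C)(C)C)c(O[Si](C)(C)C(C)(C)C)c1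
A6 | alternative 3 | methyl propiolate | COC(=O)C#C
A7 | alternative 3 | tris(tert-butyldimethylsilyl) ether of the target (identical with 18) | COC(=O)C1=CO[C@H](C)[C@@H](CO[Si](C)(C)C(C)(C)C)[C@@H]1CC(=O)OCCc1ccc(O[Si](C)(C)C(C)(C)C)c(O[Si](C)(C)C(C)(C)C)c1
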